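**Plan**
Retrosynthesis: the four phenols are masked as methyl ethers. The benzylic bond C1–C2 of the tetradecane chain and its symmetry twin C14–C13 are then cut together. This leaves two 3,5-dimethoxybenzyl anions (C7) and the C2–C13 block as 1,12-dibromododecane (C12).
Enabling feature: the two resorcinol rings are interchanged by the twofold symmetry through the C7–C8 midpoint of an unfunctionalised (CH2)14 tether, so both benzylic bonds are equivalent. Each benzylic carbon (C1, C14) lies meta to both ring oxygens, where a carbanion is stabilised by the ring and by induction and is not opposed by oxygen lone-pair donation.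
Precursor design: the anion is stored as the benzylic methyl ether. Two-electron reduction expels methoxide, so this helper group leaves in the flask in which it is used.
Forward order: O-methylation of the benzylic alcohol, then one-flask reductive lithiation and two-directional double alkylation (C7 + C12 + C7, the whole C26 skeleton), then fourfold O-demethylation. Both benzene rings are bought and no ring is formed.
Stereochemistry: the target has no stereocentre and no stereogenic double bond, so nothing has to be set.

Key step: step 2

Remark: the SMILES holds no stereodescriptor and the molecule is achiral, so "single enantiomer" is taken to mean the one constitution shown.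

Step 1
Reactants: 1 3,5-dimethoxybenzyl alcohol
Product: 3 3,5-dimethoxybenzyl methyl ether, via sodium 3,5-dimethoxybenzyloxide 2 (not isolated)
Conditions: NaH (1.2 equiv), THF, 0 °C; MeI (1.3 equiv), 0 °C → rt
Reagents that add atoms: iodomethane, CI
Why: Williamson ether synthesis, in which irreversible deprotonation of the primary benzylic alcohol and SN2 methylation of alkoxide 2 install the benzylic methoxy group, the reductively cleavable activating group for step 2 that, unlike a halide, cannot be displaced by the benzyl anion.

Step 2
Reactants: 3 3,5-dimethoxybenzyl methyl ether (2.3 equiv); 4 1,12-dibromododecane (1 equiv)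
Product: 7 1,14-bis(3,5-dimethoxyphenyl)tetradecane, via 3,5-dimethoxybenzyllithium 5 (not isolated), via 1-(13-bromotridecyl)-3,5-dimethoxybenzene 6 (not isolated)
Conditions: Li (excess), naphthalene (10 mol %), THF, −15 °C; solution decanted from Li; 4, −15 °C → rt; H2O
Reagents that add atoms: none
Why: Lithium naphthalenide transfers two electrons in turn to the arene of 3, the radical anion expels methoxide from the benzylic carbon and the benzyl radical is reduced to 3,5-dimethoxybenzyllithium 5, whose carbanion lies meta to both ring methoxy groups and is therefore stabilised by the ring and by induction without opposing lone-pair donation. 5 displaces bromide from one end of 4 in an SN2 reaction to give 6, and a second equivalent of 5 joins the C7 benzyl unit to the C13 aryl-alkyl bromide 6 in the same way, so that the bond C1–C2 and its twin C14–C13, and with them all 26 skeletal carbons, arise in one flask from a symmetric C12 core. The closest known reaction types are the arene-catalysed reductive lithiation of benzyl alkyl ethers and the alkylation of benzyllithium reagents with primary alkyl halides, run here in two directions on an α,ω-dihalide. No ring is closed and no stereocentre is formed. The step needs cleavage of the benzylic C–O bond in preference to the two aryl C–O bonds, which the far better stabilised benzyl anion secures, and it needs an anion that does not attack its own precursor, which the poor leaving group methoxide secures where a benzyl halide would give the bibenzyl by Wurtz coupling. It also needs substitution in preference to elimination and bromine–lithium exchange and a complete second displacement, which the soft delocalised nucleophile, the unhindered primary bromides, the uphill exchange to an alkyllithium and a small excess of 5 secure, the two chain ends being twelve carbons apart and hence independent.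

Step 3
Reactants: 7 1,14-bis(3,5-dimethoxyphenyl)tetradecane
Product: 9 bisnorstriatol [5,5'-(tetradecane-1,14-diyl)bis(benzene-1,3-diol)], via tetrakis(dibromoboryl) ether 8 (not isolated)
Conditions: BBr3 (6 equiv), CH2Cl2, −78 °C → rt; H2O, 0 °C
Reagents that add atoms: none
Why: Lewis acid-mediated aryl methyl ether cleavage, in which BBr3 binds each methoxy oxygen, bromide removes the methyl group by SN2 to give the aryl dibromoborate 8 and hydrolysis frees the four phenols, the saturated chain and the arenes offering no other reactive site.

**Compound list**
1 | 3,5-dimethoxybenzyl alcohol | OCc1cc(OC)cc(OC)c1 | starting material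
2 | sodium 3,5-dimethoxybenzyloxide | [Na+].[O-]Cc1cc(OC)cc(OC)c1 | intermediate
3 | 3,5-dimethoxybenzyl methyl ether [1,3-dimethoxy-5-(methoxymethyl)benzene] | COCc1cc(OC)cc(OC)c1 | intermediate
4 | 1,12-dibromododecane | BrCCCCCCCCCCCCBr | starting material
5 | 3,5-dimethoxybenzyllithium | [Li]Cc1cc(OC)cc(OC)c1 | intermediate
6 | 1-(13-bromotridecyl)-3,5-dimethoxybenzene | COc1cc(OC)cc(CCCCCCCCCCCCCBr)c1 | intermediate
7 | 1,14-bis(3,5-dimethoxyphenyl)tetradecane | COc1cc(OC)cc(CCCCCCCCCCCCCCc2cc(OC)cc(OC)c2)c1 | intermediate
8 | 1,14-bis[3,5-bis(dibromoboryloxy)phenyl]tetradecane (tetrakis(dibromoboryl) ether) | BrB(Br)Oc1cc(OB(Br)Br)cc(CCCCCCCCCCCCCCc2cc(OB(Br)Br)cc(OB(Br)Br)c2)c1 | intermediate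
9 | bisnorstriatol, 5,5'-(tetradecane-1,14-diyl)bis(benzene-1,3-diol), achiral | Oc1cc(O)cc(CCCCCCCCCCCCCCc2cc(O)cc(O)c2)c1 | target

Total step count: 3. Longest linear sequence: 3 (1 → 3 → 7 → 9).

**Steps most likely to fail**

1. Step 2.
Risk: electron transfer may run past the benzylic C–O cleavage, causing ring reduction or loss of a ring methoxy group. Residual naphthalenide may reduce the C–Br bonds, and the second displacement may stay incomplete.
Fallback: olefination in place of alkylation, making the same pair of bonds at the alkene oxidation level. It sets out from 1 and 4 and comes back at 7.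
- 1 would be oxidised with MnO2 in CH2Cl2 to 3,5-dimethoxybenzaldehyde F1.
- 4 would be heated with PPh3 (2.2 equiv) in MeCN to give dodecane-1,12-diylbis(triphenylphosphonium) dibromide F2.
- NaHMDS (2.1 equiv) in THF at 0 °C would convert F2 into dodecane-1,12-diylidenebis(triphenylphosphorane) F3.
- F3 and F1 (2.2 equiv) should undergo a double Wittig reaction to 1,14-bis(3,5-dimethoxyphenyl)tetradeca-1,13-diene F4. The alkene geometry is of no consequence.
- Hydrogenation (H2, Pd/C, EtOAc) would give 7.

2. Step 3.
Risk: cleavage of the four ethers may stall at partly methylated stages as boron aryloxides precipitate. The electron-rich tetraphenol may also suffer air oxidation during the acidic aqueous work-up.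
Fallback: a change of protecting group and of coupling polarity, with neutral hydrogenolysis as the last operation. It sets out from 4 and comes back at 9.
- 4 would be converted with Mg in THF into dodecane-1,12-diylbis(magnesium bromide) F5.
- F5 would be joined under copper catalysis (Li2CuCl4, THF, −10 °C → rt) to commercial 3,5-bis(benzyloxy)benzyl bromide (BrCc1cc(OCc2ccccc2)cc(OCc2ccccc2)c1, 2.2 equiv). This should give 1,14-bis[3,5-bis(benzyloxy)phenyl]tetradecane F6.
- H2, Pd/C in EtOAc–EtOH would remove the four benzyl groups and give 9.

3. Step 1.
Risk: incomplete alkoxide formation would leave alcohol in the ether, and traces of it would protonate the benzyllithium in step 2.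
Fallback: reversed Williamson polarity, with the benzylic carbon as the electrophile. It sets out from 1 and comes back at 3.
- 1 would be treated with SOCl2 (CH2Cl2, cat. DMF) to give 3,5-dimethoxybenzyl chloride F7.
- F7 with NaOMe in MeOH at reflux should give 3, free of hydroxylic material after distillation.

**Further compounds**
F1 | step 2 | 3,5-dimethoxybenzaldehyde | O=Cc1cc(OC)cc(OC)c1
F2 | step 2 | dodecane-1,12-diylbis(triphenylphosphonium) dibromide | [Br-].[Br-].c1ccccc1[P+](c1ccccc1)(c1ccccc1)CCCCCCCCCCCC[P+](c1ccccc1)(c1ccccc1)c1ccccc1
F3 | step 2 | dodecane-1,12-diylidenebis(triphenylphosphorane) | c1ccccc1P(c1ccccc1)(c1ccccc1)=CCCCCCCCCCCC=P(c1ccccc1)(c1ccccc1)c1ccccc1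
F4 | step 2 | 1,14-bis(3,5-dimethoxyphenyl)tetradeca-1,13-diene (alkene geometry undefined, erased on hydrogenation) | COc1cc(OC)cc(C=CCCCCCCCCCCC=Cc2cc(OC)cc(OC)c2)c1
F5 | step 3 | dodecane-1,12-diylbis(magnesium bromide) | Br[Mg]CCCCCCCCCCCC[Mg]Br
F6 | step 3 | 1,14-bis[3,5-bis(benzyloxy)phenyl]tetradecane | c1ccccc1COc1cc(OCc2ccccc2)cc(CCCCCCCCCCCCCCc2cc(OCc3ccccc3)cc(OCc3ccccc3)c2)c1
F7 | step 1 | 3,5-dimethoxybenzyl chloride | ClCc1cc(OC)cc(OC)c1
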